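## The problem

CNP0299956.1 (21) is a trans-2-aryl-3-methyl-2,3-dihydrobenzofuran. Ring A carries a methoxy group at C7 and an (E)-propenyl chain at C5, and C2 is bonded to C1' of ring B, a 3-hydroxy-4,5-dimethoxyphenyl group. A synthesis has to join ring B to C2, make the dihydrofuran ring, and set the adjacent stereocentres C2 and C3 as 2S,3S. C3 (benzylic, methyl-bearing) cannot be corrected once made, whereas C2 can be equilibrated for as long as it carries a carbonyl group; C3 can therefore dictate the trans relationship thermodynamically, and only the absolute sense of C3 needs an outside source. The finished C2–O bond is a benzylic ether para to the C4' methoxy group and ionises under acid with loss of the C2 configuration, and the (E)-propenyl styrene will not survive hydrogenation, electrophilic halogen, strong acid or radical chain conditions, so the last operations must be neutral and mild. Ring B has three adjacent oxygens of which only the one at C3' is free; with a ready-made aryl building block this means telling phenols apart and carrying a protecting group to the end. The same pattern is the imprint of a squaric ester: C3'(OH), C4'(OMe), C5'(OMe) and C6'(H) correspond to C1, C2, C3 and C4 of a 2,3-dimethoxycyclobutenone, and C1'–C2' to a 1,1-disubstituted alkene on C2, so ring B can be grown on a complete dihydrobenzofuran by one cross-coupling (C1'–C6') and one electrocyclic closure (C2'–C3').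

## Retrosynthesis

**21 ⇒ 14 + 17.** The bonds C1'–C6' and C2'–C3' are cut, which takes ring B apart into the α-stannylvinyl dihydrobenzofuran 14 and the chlorocyclobutenone 17. Against the neighbouring cuts (C2–C1' with a preformed aryl group, or closing the dihydrofuran ring last), this one needs no phenol protection and no differentiation of the three oxygens, runs without acid or base, and ends in 21 itself. Precursor 14 is simpler by a whole ring and already holds both stereocentres. The forward reaction must couple at the chlorine-bearing carbon of 17, leave the propenyl group and the allylic C2–O bond alone, and let the 4-alkenylcyclobutenone 18 open to dienylketene 19 and close to dienone 20 at or below 100 °C.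

**17 ⇒ 16 ⇒ 15.** The C–Cl bond is traced to the C–OH bond of 16, and the C4–H bond to hydride addition to dimethyl squarate 15. No other source offers both methoxy groups already in place on a four-membered ring. The chlorination must never set acid free, because 16 and 17 both ionise easily at C4.

**14 ⇒ 13 ⇒ 12 ⇒ 11.** The C–Sn and C–H bonds across C1'=C2' are removed to give alkyne 13; the terminal carbon (C2') is then cut off to give aldehyde 12, which is ester 11 one oxidation level down. The ester carbon of 11 thus becomes C1' of ring B. Hydrostannation is preferred to an enol triflate route because it is one step and its regiochemistry is helped by the propargylic oxygen; it must run without radical initiation so that the propenyl group is untouched. The homologation must not disturb C2, which is α to the aldehyde; since C3 is fixed, epimerisation could only give the less stable cis diastereomer, never the enantiomer.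

**11 ⇒ 10 ⇒ 8.** Ester 11 is one enantiomer of racemic trans ester 10, and 10 arises by adding two hydrogens across C2=C3 of benzofuran 8. This cut is preferred because 8 is flat and quickly made. The price is a racemate containing some cis isomer 9: the cis/trans question is settled by enolate equilibration at C2, the absolute configuration by a resolution. A catalytic asymmetric hydrogenation of a benzofuran-2-carboxylate would be more economical but is not secure enough on this substitution pattern to build on.

**8 ⇒ 6 + 7.** The C5–propenyl bond is cut to aryl bromide 6 and alkenylboronate 7. The coupling is placed before the reduction so that the aryl bromide does not meet magnesium, and long before tin enters the molecule; it must keep the (E) geometry.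

**6 ⇒ 2 + 3 ⇒ 1.** O1–C2 and C2=C3 are cut, leading to bromophenol ketone 2 and methyl bromoacetate 3 through ether 4 and aldol adduct 5; the acetyl methyl group of 2 becomes the C3 methyl group. Compound 2 comes from 1 by bromination para to the hydroxyl group.

## Roads not taken

**Alternative 1:** The C2–C3 bond is cut. Diazoacetate A1, with ring B attached as a benzyl ether of the ring A phenol, would be decomposed by Rh2(R-PTTL)4; the rhodium carbene at C3 inserts into the benzylic C2–H bond and closes the dihydrofuran ring to the cis ester A2.
- Merits: a catalytic step sets the absolute configuration at C2, this insertion is established for closely related 2-aryl-2,3-dihydrobenzofuran-3-carboxylates, and ring B arrives ready-made.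
- Weak points for this target: the insertion gives the cis isomer, so C3 must be epimerised; the C3 ester then has to be cut down to a methyl group (reduction, activation, hydride displacement); the propenyl group is still to be coupled and the silyl ether removed. That is about six operations after the key step, and ring B needs its three oxygens differentiated beforehand.
- Comparison: in absolute stereocontrol and in precedent on the real skeleton this road is better, since the chosen plan pays for its stereochemistry with a resolution. The chosen plan sets against it that the C3 methyl group is present from the first step, that no phenol is ever protected or differentiated, and that nothing follows the key step.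

**Alternative 2:** The C3–C3a and O1–C7a bonds are cut. Aryl iodide A3 and cis epoxide A4 would react under Pd(OAc)2, a phosphine, norbornene and base: the ortho C–H carbon opens the epoxide at the methyl-bearing carbon with inversion, and the alkoxide closes on the ipso carbon, giving trans ester A5.
- Merits: it is the most convergent plan, both ring bonds form in one operation, the cis epoxide maps stereospecifically onto the trans product, and the epoxide could come from an asymmetric epoxidation of the cis alkene.
- Weak points: the annulation is established for terminal or lightly substituted epoxides. Here the palladacycle must attack the methyl-bearing carbon of an internal epoxide whose benzylic carbon, activated by an electron-rich ring, is the electronically preferred site, and which can also isomerise to a ketone. Afterwards the C5 ester must be turned into an (E)-propenyl group (reduction, oxidation, olefination with geometry control) and the methoxymethyl ether removed with acid, which threatens C2.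
- Comparison: if the epoxide opening were regioselective, this road would be shorter and enantioselective without a resolution. The chosen plan sets against it stereocentres made by robust classical chemistry, a propenyl group of defined geometry from a boronate, and no acid step near the end.

**Alternative 3:** Ring A is taken apart at C3a–C7a and C4–C5. Heating pyrone A6, whose 3-oxygen carries the ring B carbinol with a terminal alkyne, would give a [4+2] adduct that loses CO2 and delivers silyl ether A7, one desilylation from the target.
- Merits: like the chosen plan it is a late benzannulation; the stereodiad would be made in an open chain by reliable asymmetric C–C bond formation, so no resolution is needed.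
- Weak points: A6 is not available and must be built with three different substituents. Its 3-hydroxyl must be etherified with an electron-rich secondary benzylic alcohol with clean inversion, where ionisation would erase C2. The dienophile is an unactivated alkyne that needs high temperature, and the propenyl group on the pyrone offers a second diene.
- Comparison: A7 would carry catalyst-derived absolute configuration, which the chosen plan lacks. The chosen plan sets against it that both partners of its key step come from short sequences on commercial materials, that coupling and ring expansion run at or below 100 °C, and that the C3' hydroxyl is never protected.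

Key step: step 11

Assumption: the (2S,3S) enantiomer of 10 is identified after the separation in step 5 by an independent assignment (X-ray analysis of the derived acid as its salt with an amine of known configuration); 1, 3, 7, 15 and all reagents and catalysts are taken as purchasable.

## Route

Step 1
Reactants: 1 1-(2-hydroxy-3-methoxyphenyl)ethanone
Product: 2 1-(5-bromo-2-hydroxy-3-methoxyphenyl)ethanone
Conditions: NBS, MeCN, 0 °C to rt
Reagents that add atoms: N-bromosuccinimide, O=C1CCC(=O)N1Br
Why: Electrophilic aromatic bromination; the hydroxyl group directs para because both of its ortho positions are occupied, and this position is also meta to the acetyl group, so C5 is the only strongly activated site.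

Step 2
Reactants: 2 1-(5-bromo-2-hydroxy-3-methoxyphenyl)ethanone; 3 methyl bromoacetate
Product: 6 methyl 5-bromo-7-methoxy-3-methyl-1-benzofuran-2-carboxylate, via aryloxyacetate 4 (not isolated), via aldol adduct 5 (not isolated)
Conditions: K2CO3, 4 Å sieves, DMF, 60 °C, then 110 °C
Reagents that add atoms: none
Why: Williamson ether synthesis followed by intramolecular aldol condensation of the ester enolate onto the ortho acetyl group (Rap–Stoermer-type benzofuran synthesis); dehydration of 5 is driven by aromatisation of the furan ring.

Step 3
Reactants: 6 methyl 5-bromo-7-methoxy-3-methyl-1-benzofuran-2-carboxylate; 7 4,4,5,5-tetramethyl-2-[(E)-prop-1-enyl]-1,3,2-dioxaborolane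
Product: 8 methyl 7-methoxy-3-methyl-5-[(E)-prop-1-enyl]-1-benzofuran-2-carboxylate
Conditions: PdCl2(dppf) (3 mol %), K3PO4, dioxane/H2O, 80 °C
Reagents that add atoms: none
Why: Suzuki–Miyaura coupling of an aryl bromide with an (E)-alkenylboronate, which proceeds with retention of alkene geometry; the aromatic ester tolerates the phosphate base.

Step 4
Reactants: 8 methyl 7-methoxy-3-methyl-5-[(E)-prop-1-enyl]-1-benzofuran-2-carboxylate
Product: 10 methyl (2RS,3RS)-7-methoxy-3-methyl-5-[(E)-prop-1-enyl]-2,3-dihydro-1-benzofuran-2-carboxylate (racemic trans), via cis ester 9 (not isolated)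
Conditions: Mg turnings, MeOH, 0 °C to rt; then NaOMe, MeOH, rt
Reagents that add atoms: none
Why: Dissolving-metal conjugate reduction (Mg/MeOH) of the C2=C3 bond, which is conjugated to the ester and accepts an electron far more readily than the isolated styrene. Both stereocentres are created here as a racemate; methoxide then equilibrates C2 through the ester enolate, so that the fixed C3 methyl group drives the ester to the trans position and the cis ester 9 is drained.

Step 5
Reactants: 10 methyl (2RS,3RS)-7-methoxy-3-methyl-5-[(E)-prop-1-enyl]-2,3-dihydro-1-benzofuran-2-carboxylate (racemic trans)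
Product: 11 methyl (2S,3S)-7-methoxy-3-methyl-5-[(E)-prop-1-enyl]-2,3-dihydro-1-benzofuran-2-carboxylate
Conditions: preparative SFC on amylose tris(3,5-dimethylphenylcarbamate), CO2/MeOH, 35 °C
Reagents that add atoms: none
Why: Resolution by chromatography on a chiral stationary phase; no bond changes, and the step supplies the absolute configuration of C2 and C3, neither of which is inverted later.

Step 6
Reactants: 11 methyl (2S,3S)-7-methoxy-3-methyl-5-[(E)-prop-1-enyl]-2,3-dihydro-1-benzofuran-2-carboxylate
Product: 12 (2S,3S)-7-methoxy-3-methyl-5-[(E)-prop-1-enyl]-2,3-dihydro-1-benzofuran-2-carbaldehyde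
Conditions: i-Bu2AlH (1.05 equiv), CH2Cl2, −78 °C; aq. potassium sodium tartrate; used crude
Reagents that add atoms: none
Why: Partial reduction of an ester with i-Bu2AlH; the α-aryloxy oxygen chelates aluminium and holds the tetrahedral intermediate until work-up, so the aldehyde is not reduced further.

Step 7
Reactants: 12 (2S,3S)-7-methoxy-3-methyl-5-[(E)-prop-1-enyl]-2,3-dihydro-1-benzofuran-2-carbaldehyde
Product: 13 (2S,3S)-2-ethynyl-7-methoxy-3-methyl-5-[(E)-prop-1-enyl]-2,3-dihydro-1-benzofuran
Conditions: dimethyl (1-diazo-2-oxopropyl)phosphonate, K2CO3, MeOH, 0 °C to rt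
Reagents that add atoms: dimethyl (1-diazo-2-oxopropyl)phosphonate, CC(=O)C(=[N+]=[N-])P(=O)(OC)OC
Why: Seyferth–Gilbert homologation in the Ohira–Bestmann modification under mild carbonate base. Because C3 is fixed, enolisation of the aldehyde at C2 could only lead to the disfavoured and separable cis diastereomer, so enantiomeric purity is not at stake.

Step 8
Reactants: 13 (2S,3S)-2-ethynyl-7-methoxy-3-methyl-5-[(E)-prop-1-enyl]-2,3-dihydro-1-benzofuran
Product: 14 tributyl{1-[(2S,3S)-7-methoxy-3-methyl-5-[(E)-prop-1-enyl]-2,3-dihydro-1-benzofuran-2-yl]ethenyl}stannane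
Conditions: Bu3SnH, Mo(CO)3(CNtBu)3 (5 mol %), hydroquinone (cat.), THF, 55 °C; chromatography on Et3N-treated silica
Reagents that add atoms: tributyltin hydride, CCCC[SnH](CCCC)CCCC
Why: Mo(CO)3(CNtBu)3-catalysed hydrostannation of a terminal alkyne with a propargylic oxygen, which places tin on the internal carbon by syn addition; hydroquinone suppresses radical chain hydrostannation so that the propenyl group is left alone.

Step 9
Reactants: 15 dimethyl squarate (3,4-dimethoxycyclobut-3-ene-1,2-dione)
Product: 16 4-hydroxy-2,3-dimethoxycyclobut-2-en-1-one (racemic)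
Conditions: LiAlH(OtBu)3 (1.0 equiv), THF, −78 °C; cold aq. potassium sodium tartrate; used crude
Reagents that add atoms: none
Why: 1,2-Reduction of one carbonyl group of a squaric diester by a bulky, mild hydride stops at the hydroxycyclobutenone because the remaining carbonyl is a deactivated vinylogous ester; the new stereocentre is racemic and disappears in step 11.

Step 10
Reactants: 16 4-hydroxy-2,3-dimethoxycyclobut-2-en-1-one (racemic)
Product: 17 4-chloro-2,3-dimethoxycyclobut-2-en-1-one (racemic)
Conditions: 1-chloro-N,N,2-trimethylprop-1-en-1-amine, CH2Cl2, 0 °C; concentrate cold and use at once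
Reagents that add atoms: 1-chloro-N,N,2-trimethylprop-1-en-1-amine, CC(C)=C(Cl)N(C)C
Why: Deoxychlorination of a secondary alcohol with an α-chloroenamine under neutral conditions, through an alkoxyiminium chloride and SN2 displacement at the carbon α to the ketone; no acid is set free, which keeps the ionisation of C4 in check.

Step 11
Reactants: 14 tributyl{1-[(2S,3S)-7-methoxy-3-methyl-5-[(E)-prop-1-enyl]-2,3-dihydro-1-benzofuran-2-yl]ethenyl}stannane; 17 4-chloro-2,3-dimethoxycyclobut-2-en-1-one (1.5 equiv)
Product: 21 5-[(2S,3S)-7-methoxy-3-methyl-5-[(E)-prop-1-enyl]-2,3-dihydro-1-benzofuran-2-yl]-2,3-dimethoxyphenol (CNP0299956.1), via cyclobutenone 18 (not isolated), via dienylketene 19 (not isolated), via cyclohexadienone 20 (not isolated)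
Conditions: PdCl2(PhCN)2 (5 mol %), tri(2-furyl)phosphine (10 mol %), dioxane, 50 °C, then 100 °C
Reagents that add atoms: none
Why: Zerovalent palladium, formed from PdCl2(PhCN)2 and tri(2-furyl)phosphine, inserts into the allylic, α-keto C–Cl bond of 17; the alkenyl group of 14 is transferred from tin and reductive elimination at the former chlorine-bearing carbon forms C1'–C6' in 18. The closest known reaction type is the Stille coupling of 4-chlorocyclobutenones with alkenylstannanes followed by thermal ring expansion of the 4-alkenylcyclobutenone to a phenol. On warming, 18 opens by conrotatory 4π electrocyclisation to dienylketene 19; the opening is reversible, and only the isomer with the alkenyl group turned inward goes on. Ring B is closed by thermal disrotatory 6π electrocyclisation of 19, the ketene carbon bonding to the terminal methylene (C2'–C3'), and the resulting cyclohexadienone 20 enolises to the phenol. No stereocentre is created: the C4 centre of 17 and 18 is destroyed, and C2 and C3 of the dihydrobenzofuran lie outside the reacting π system. The step needs coupling at C4 of the cyclobutenone and not at the methoxy-bearing terminus of the oxocyclobutenylpalladium; C4 is the unsubstituted terminus and coupling there keeps the conjugated vinylogous ester. Connectivity then fixes the oxygen pattern: the ketene carbon becomes C3'–OH and the two squarate methoxy carbons become C4' and C5'. Chemoselectivity over the propenyl group rests on the fact that only the stannylated alkene can transmetalate, and the weakly donating tri(2-furyl)phosphine should keep transmetalation fast enough for reductive elimination to precede β-aryloxide loss.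

## Compound list

1 | 1-(2-hydroxy-3-methoxyphenyl)ethanone | CC(=O)c1cccc(OC)c1O | starting material
2 | 1-(5-bromo-2-hydroxy-3-methoxyphenyl)ethanone | CC(=O)c1cc(Br)cc(OC)c1O | intermediate
3 | methyl bromoacetate | COC(=O)CBr | starting material
4 | methyl 2-(2-acetyl-4-bromo-6-methoxyphenoxy)acetate | COC(=O)COc1c(OC)cc(Br)cc1C(C)=O | intermediate
5 | methyl 5-bromo-3-hydroxy-7-methoxy-3-methyl-2,3-dihydro-1-benzofuran-2-carboxylate (mixture of diastereomers) | COC(=O)C1Oc2c(OC)cc(Br)cc2C1(C)O | intermediate
6 | methyl 5-bromo-7-methoxy-3-methyl-1-benzofuran-2-carboxylate | COC(=O)c1oc2c(OC)cc(Br)cc2c1C | intermediate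
7 | 4,4,5,5-tetramethyl-2-[(E)-prop-1-enyl]-1,3,2-dioxaborolane | C/C=C/B1OC(C)(C)C(C)(C)O1 | starting material
8 | methyl 7-methoxy-3-methyl-5-[(E)-prop-1-enyl]-1-benzofuran-2-carboxylate | COC(=O)c1oc2c(OC)cc(/C=C/C)cc2c1C | intermediate
9 | methyl (2RS,3SR)-7-methoxy-3-methyl-5-[(E)-prop-1-enyl]-2,3-dihydro-1-benzofuran-2-carboxylate (racemic cis; one enantiomer drawn) | C/C=C/c1cc(OC)c2c(c1)[C@H](C)[C@H](C(=O)OC)O2 | intermediate
10 | methyl (2RS,3RS)-7-methoxy-3-methyl-5-[(E)-prop-1-enyl]-2,3-dihydro-1-benzofuran-2-carboxylate (racemic trans; one enantiomer drawn) | C/C=C/c1cc(OC)c2c(c1)[C@H](C)[C@@H](C(=O)OC)O2 | intermediate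
11 | methyl (2S,3S)-7-methoxy-3-methyl-5-[(E)-prop-1-enyl]-2,3-dihydro-1-benzofuran-2-carboxylate | C/C=C/c1cc(OC)c2c(c1)[C@H](C)[C@@H](C(=O)OC)O2 | intermediate
12 | (2S,3S)-7-methoxy-3-methyl-5-[(E)-prop-1-enyl]-2,3-dihydro-1-benzofuran-2-carbaldehyde | C/C=C/c1cc(OC)c2c(c1)[C@H](C)[C@@H](C=O)O2 | intermediate
13 | (2S,3S)-2-ethynyl-7-methoxy-3-methyl-5-[(E)-prop-1-enyl]-2,3-dihydro-1-benzofuran | C/C=C/c1cc(OC)c2c(c1)[C@H](C)[C@@H](C#C)O2 | intermediate
14 | tributyl{1-[(2S,3S)-7-methoxy-3-methyl-5-[(E)-prop-1-enyl]-2,3-dihydro-1-benzofuran-2-yl]ethenyl}stannane | C/C=C/c1cc(OC)c2c(c1)[C@H](C)[C@@H](C(=C)[Sn](CCCC)(CCCC)CCCC)O2 | intermediate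
15 | dimethyl squarate (3,4-dimethoxycyclobut-3-ene-1,2-dione) | COC1=C(OC)C(=O)C1=O | starting material
16 | 4-hydroxy-2,3-dimethoxycyclobut-2-en-1-one (racemic) | COC1=C(OC)C(O)C1=O | intermediate
17 | 4-chloro-2,3-dimethoxycyclobut-2-en-1-one (racemic) | COC1=C(OC)C(Cl)C1=O | intermediate
18 | 2,3-dimethoxy-4-{1-[(2S,3S)-7-methoxy-3-methyl-5-[(E)-prop-1-enyl]-2,3-dihydro-1-benzofuran-2-yl]ethenyl}cyclobut-2-en-1-one (both epimers at C4) | C/C=C/c1cc(OC)c2c(c1)[C@H](C)[C@@H](C(=C)C1C(=O)C(OC)=C1OC)O2 | intermediate
19 | (3E)-2,3-dimethoxy-5-[(2S,3S)-7-methoxy-3-methyl-5-[(E)-prop-1-enyl]-2,3-dihydro-1-benzofuran-2-yl]hexa-1,3,5-trien-1-one (alkenyl group cis to the ketene carbon) | C/C=C/c1cc(OC)c2c(c1)[C@H](C)[C@@H](C(=C)/C=C(OC)\C(OC)=C=O)O2 | intermediate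
20 | 2,3-dimethoxy-5-[(2S,3S)-7-methoxy-3-methyl-5-[(E)-prop-1-enyl]-2,3-dihydro-1-benzofuran-2-yl]cyclohexa-2,4-dien-1-one | C/C=C/c1cc(OC)c2c(c1)[C@H](C)[C@@H](C1=CC(OC)=C(OC)C(=O)C1)O2 | intermediate
21 | 5-[(2S,3S)-7-methoxy-3-methyl-5-[(E)-prop-1-enyl]-2,3-dihydro-1-benzofuran-2-yl]-2,3-dimethoxyphenol (CNP0299956.1) | C/C=C/c1cc(OC)c2c(c1)[C@H](C)[C@@H](c1cc(O)c(OC)c(OC)c1)O2 | target

## Step count and least certain steps

Total: 11 steps. Longest linear sequence: 9 steps (steps 1–8 and 11); the chloride branch (steps 9 and 10) joins at step 11.

**Step 11 (key step).**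
- Most likely failure: loss of the chloride by ionisation at C4 and irreversible demethylation before zerovalent palladium can insert, because the cation is a 2π-stabilised oxocyclobutenyl cation.
- Next most likely: reductive elimination at the methoxy-bearing terminus of the oxocyclobutenylpalladium, or slow transmetalation of the hindered 1,1-disubstituted stannane, which would let protodestannylation or β-aryloxide loss from the alkenylpalladium compete.
- Fallback (nucleophilic addition in place of cross-coupling): it sets out from 14 and returns at 21. Tin–lithium exchange (n-BuLi, THF, −78 °C) and addition to dimethyl squarate 15 should give the 4-alkenyl-4-hydroxycyclobutenone F1. Heating in toluene at 110 °C should expand it, by the same 4π-opening and 6π-closure, to the hydroquinone F2, which carries one oxygen too many, at C6'. The less hindered C3' hydroxyl is silylated (TIPSCl, imidazole) to give the mono-silyl ether F3. The C6' hydroxyl is converted with Tf2O and pyridine into the aryl triflate F4, which is reduced (Pd(OAc)2, dppf, HCO2H, Et3N, DMF) to the silyl ether of the target F5. Bu4NF then releases 21.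

**Step 10.**
- Most likely failure: ionisation of the activated alkoxy intermediate or of the chloride itself during formation or concentration, followed by chloride return at the methoxy-bearing carbon and loss of chloromethane, or hydrolysis by adventitious water.
- Fallback (a storable ester in place of a halide): it sets out from 16 and returns at 18. Acylation with ClCO2Me and pyridine in CH2Cl2 at 0 °C should give the allylic methyl carbonate F6. Under Pd2(dba)3 and tri(2-furyl)phosphine it is ionised only by zerovalent palladium, with loss of CO2, and the methoxide set free assists transfer of the alkenyl group from 14.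

**Step 8.**
- Most likely failure: delivery of tin to the terminal carbon if the propargylic aryl ether directs poorly next to the C3 branch, and protodestannylation during purification.
- Fallback (regiochemistry fixed by construction): it sets out from 11 and returns at 14. Me(MeO)NH·HCl and i-PrMgCl give the Weinreb amide F7, MeMgBr gives the methyl ketone F8, kinetic enolisation at the methyl group with KN(SiMe3)2 and PhNTf2 at −78 °C gives the enol triflate F9, and Pd(PPh3)4, (Bu3Sn)2 and LiCl convert it into 14.

**Step 4.**
- Most likely failure: spread of the single-electron reduction to the propenyl double bond, reductive cleavage of the C2–O bond α to the ester, or incomplete equilibration to trans.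
- Fallback (reduction before the propenyl group exists): it sets out from 6 and returns at 10. Mg in MeOH followed by NaOMe, run cold with the minimum of metal to spare the aryl bromide, should give the racemic trans bromo ester F10, which is then coupled with 7 under the conditions of step 3.

**Step 5.**
- Most likely failure: insufficient separation of the enantiomers at a useful loading.
- Fallback (classical resolution through diastereomeric salts): it sets out from 10 and returns at 11. LiOH in THF/H2O gives the racemic trans acid F11; crystallisation with 1-phenylethylamine of the appropriate hand gives the diastereomeric salt F12; dilute acid releases the (2S,3S) acid F13, which MeI and K2CO3 in DMF convert into 11. The amine enantiomer used is the one that crystallises with the (2S,3S) acid.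

Further compounds

F1 | step 11 | 4-hydroxy-2,3-dimethoxy-4-{1-[(2S,3S)-7-methoxy-3-methyl-5-[(E)-prop-1-enyl]-2,3-dihydro-1-benzofuran-2-yl]ethenyl}cyclobut-2-en-1-one (both epimers at the carbinol carbon) | C/C=C/c1cc(OC)c2c(c1)[C@H](C)[C@@H](C(=C)C1(O)C(=O)C(OC)=C1OC)O2
F2 | step 11 | 2,3-dimethoxy-5-[(2S,3S)-7-methoxy-3-methyl-5-[(E)-prop-1-enyl]-2,3-dihydro-1-benzofuran-2-yl]benzene-1,4-diol | C/C=C/c1cc(OC)c2c(c1)[C@H](C)[C@@H](c1cc(O)c(OC)c(OC)c1O)O2
F3 | step 11 | 2,3-dimethoxy-6-[(2S,3S)-7-methoxy-3-methyl-5-[(E)-prop-1-enyl]-2,3-dihydro-1-benzofuran-2-yl]-4-[tri(propan-2-yl)silyl]oxyphenol | C/C=C/c1cc(OC)c2c(c1)[C@H](C)[C@@H](c1cc(O[Si](C(C)C)(C(C)C)C(C)C)c(OC)c(OC)c1O)O2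
F4 | step 11 | 2,3-dimethoxy-6-[(2S,3S)-7-methoxy-3-methyl-5-[(E)-prop-1-enyl]-2,3-dihydro-1-benzofuran-2-yl]-4-[tri(propan-2-yl)silyl]oxyphenyl trifluoromethanesulfonate | C/C=C/c1cc(OC)c2c(c1)[C@H](C)[C@@H](c1cc(O[Si](C(C)C)(C(C)C)C(C)C)c(OC)c(OC)c1OS(=O)(=O)C(F)(F)F)O2
F5 | step 11 | {5-[(2S,3S)-7-methoxy-3-methyl-5-[(E)-prop-1-enyl]-2,3-dihydro-1-benzofuran-2-yl]-2,3-dimethoxyphenoxy}tri(propan-2-yl)silane | C/C=C/c1cc(OC)c2c(c1)[C@H](C)[C@@H](c1cc(O[Si](C(C)C)(C(C)C)C(C)C)c(OC)c(OC)c1)O2
F6 | step 10 | 2,3-dimethoxy-4-oxocyclobut-2-en-1-yl methyl carbonate (racemic) | COC(=O)OC1C(=O)C(OC)=C1OC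
F7 | step 8 | (2S,3S)-N,7-dimethoxy-N,3-dimethyl-5-[(E)-prop-1-enyl]-2,3-dihydro-1-benzofuran-2-carboxamide | C/C=C/c1cc(OC)c2c(c1)[C@H](C)[C@@H](C(=O)N(C)OC)O2
F8 | step 8 | 1-[(2S,3S)-7-methoxy-3-methyl-5-[(E)-prop-1-enyl]-2,3-dihydro-1-benzofuran-2-yl]ethanone | C/C=C/c1cc(OC)c2c(c1)[C@H](C)[C@@H](C(C)=O)O2
F9 | step 8 | 1-[(2S,3S)-7-methoxy-3-methyl-5-[(E)-prop-1-enyl]-2,3-dihydro-1-benzofuran-2-yl]ethenyl trifluoromethanesulfonate | C/C=C/c1cc(OC)c2c(c1)[C@H](C)[C@@H](C(=C)OS(=O)(=O)C(F)(F)F)O2
F10 | step 4 | methyl (2RS,3RS)-5-bromo-7-methoxy-3-methyl-2,3-dihydro-1-benzofuran-2-carboxylate (racemic trans; one enantiomer drawn) | Brc1cc(OC)c2c(c1)[C@H](C)[C@@H](C(=O)OC)O2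
F11 | step 5 | (2RS,3RS)-7-methoxy-3-methyl-5-[(E)-prop-1-enyl]-2,3-dihydro-1-benzofuran-2-carboxylic acid (racemic trans; one enantiomer drawn) | C/C=C/c1cc(OC)c2c(c1)[C@H](C)[C@@H](C(=O)O)O2
F12 | step 5 | 1-phenylethylammonium (2S,3S)-7-methoxy-3-methyl-5-[(E)-prop-1-enyl]-2,3-dihydro-1-benzofuran-2-carboxylate (single diastereomer; the SMILES omits the configuration of the amine) | C/C=C/c1cc(OC)c2c(c1)[C@H](C)[C@@H](C(=O)[O-])O2.CC([NH3+])c1ccccc1
F13 | step 5 | (2S,3S)-7-methoxy-3-methyl-5-[(E)-prop-1-enyl]-2,3-dihydro-1-benzofuran-2-carboxylic acid | C/C=C/c1cc(OC)c2c(c1)[C@H](C)[C@@H](C(=O)O)O2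
A1 | alternative 1 | methyl 2-[5-bromo-2-({3-[tert-butyl(dimethyl)silyl]oxy-4,5-dimethoxyphenyl}methoxy)-3-methoxyphenyl]-2-diazoacetate | COC(=O)C(=[N+]=[N-])c1cc(Br)cc(OC)c1OCc1cc(O[Si](C)(C)C(C)(C)C)c(OC)c(OC)c1
A2 | alternative 1 | methyl (2S,3R)-5-bromo-2-{3-[tert-butyl(dimethyl)silyl]oxy-4,5-dimethoxyphenyl}-7-methoxy-2,3-dihydro-1-benzofuran-3-carboxylate (cis) | Brc1cc(OC)c2c(c1)[C@@H](C(=O)OC)[C@@H](c1cc(O[Si](C)(C)C(C)(C)C)c(OC)c(OC)c1)O2
A3 | alternative 2 | methyl 4-iodo-3-methoxybenzoate | COC(=O)c1ccc(I)c(OC)c1
A4 | alternative 2 | (2R,3S)-2-[3-(methoxymethoxy)-4,5-dimethoxyphenyl]-3-methyloxirane (cis) | O1[C@@H](C)[C@H]1c1cc(OCOC)c(OC)c(OC)c1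
A5 | alternative 2 | methyl (2S,3S)-7-methoxy-2-[3-(methoxymethoxy)-4,5-dimethoxyphenyl]-3-methyl-2,3-dihydro-1-benzofuran-5-carboxylate | COC(=O)c1cc(OC)c2c(c1)[C@H](C)[C@@H](c1cc(OCOC)c(OC)c(OC)c1)O2
A6 | alternative 3 | 3-{[(1S,2S)-1-{3-[tert-butyl(dimethyl)silyl]oxy-4,5-dimethoxyphenyl}-2-methylbut-3-yn-1-yl]oxy}-4-methoxy-6-[(E)-prop-1-enyl]-2H-pyran-2-one | C/C=C/c1cc(OC)c(O[C@H](c2cc(O[Si](C)(C)C(C)(C)C)c(OC)c(OC)c2)[C@@H](C)C#C)c(=O)o1
A7 | alternative 3 | tert-butyl{5-[(2S,3S)-7-methoxy-3-methyl-5-[(E)-prop-1-enyl]-2,3-dihydro-1-benzofuran-2-yl]-2,3-dimethoxyphenoxy}dimethylsilane | C/C=C/c1cc(OC)c2c(c1)[C@H](C)[C@@H](c1cc(O[Si](C)(C)C(C)(C)C)c(OC)c(OC)c1)O2
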